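Count the reagent left, not the product made, and hold it against the target standing.

| flask | substrate | reagent | temperature | remark | time |
|---|---|---|---|---|---|
| violet | 0.054 M | 0.090 M | 2 °C | run made earlier |  |
| red | 0.10 M | 0.090 M | 19 °C | run made earlier |  |
| amber | 0.19 M | 0.090 M | 2 °C | run made earlier |  |
| eta | 0.050 M | 0.0900 M |  | at 25 °C until 6.0 h, from then on at −5 °C | 12 h |
| zeta | 0.20 M | 0.0900 M |  | at 25 °C throughout | 12 h |

| run | time / h | target / % | isomer of the product / % | side product / % |
|---|---|---|---|---|
| violet | 2.50 | 2.5 | 1.2 | 0.8 |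
| violet | 6.00 | 4.4 | 1.4 | 0 |
| violet | 12.0 | 6.7 | 3.6 | 0.9 |
| violet | 20.0 | 10.0 | 4.9 | 1.9 |
| red | 1.50 | 4.0 | 1.8 | 1.0 |
| red | 3.00 | 8.7 | 3.6 | 1.8 |
| red | 5.00 | 11.4 | 4.8 | 4.4 |
| red | 6.00 | 12.9 | 6.8 | 6.9 |
| amber | 1.50 | 1.7 | 0.8 | 0.9 |
| amber | 3.00 | 2.1 | 0.2 | 0.3 |
| amber | 8.00 | 4.2 | 1.5 | 0.2 |
| amber | 20.0 | 8.2 | 3.8 | 5.1 |

(standard deviation of a reading: 0.5 percentage points)

- percentages count the substrate that a species holds: one side product counts as two

* the winner by share of target in all that became target or isomer of the product or side product; "neither" if no more than 2 percentage points parts them (eta / zeta / neither)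
* share of target in all that became target or isomer of the product or side product, eta
* share of target in all that became target or isomer of the product or side product, zeta

In the red run the side product lags, then climbs, so we take it as target joined to substrate. Target is then made at a rate proportional to [substrate][reagent] and used at a rate proportional to [substrate][target]. We follow these two rates: [substrate] cancels from their ratio.

Between 3.00 h and 6.00 h of the red run, 2.6 percentage points of target went into side product, out of 6.8 points made. Meanwhile [target] averaged 0.0108 M and [reagent], the charge less what target, isomer of the product and side product hold, averaged 0.0718 M. This gives the reading 2.51, our loss factor s, the rate constant of using target over that of making it (a selectivity factor).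

Made over used is therefore [reagent]/(s[target]), and in this reckoning, which counts no way back, target stops gaining at [target] = [reagent]/s. We take s unchanged at 25 °C. At the charged reagent this ceiling is 0.0358 M, and used reagent lowers it further.

| flask | substrate charged | ceiling, of substrate charged |
|---|---|---|
| eta | 0.050 M | 71.6 % |
| zeta | 0.20 M | 17.9 % |

Zeta's ceiling stands lower than eta's, so we commit to eta. Our reckoning gives a winner, not a share.

The forecast says eta, with 54 % for eta and 24 % for zeta, holding that in zeta “target is heavily eaten by substrate”.

The flask gives eta: 51.9 % for eta against 11.7 % for zeta.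

    substrate + reagent ⇌ target (K = 29.0 M⁻¹, k = 2.10 × 10⁻⁴ M⁻¹ s⁻¹, Ea = 69.0 kJ mol⁻¹, ΔH = −59.0 kJ mol⁻¹)
    substrate + reagent ⇌ isomer of the product (K = 22.0 M⁻¹, k = 7.90 × 10⁻⁵ M⁻¹ s⁻¹, Ea = 66.0 kJ mol⁻¹, ΔH = 22.0 kJ mol⁻¹)
    substrate + target → side product (k = 4.60 × 10⁻⁴ M⁻¹ s⁻¹, Ea = 69.0 kJ mol⁻¹)
    (constants at 25 °C)

At 12.0 h zeta holds [reagent] 0.0212 M and [target] 0.0125 M, so with our reading s made over used comes to 0.676, below one, and target has gone from 8.67 % at 6.00 h to 6.24 %. The neighbouring flask is zeta with 0.22 M of reagent. Its reagent left, 44.1 % of its charge, puts the ceiling at 19.3 % of the substrate charged, and at 12.0 h that flask holds 19.4 % target, a share of 22.3 %.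

The earlier runs and the new flask stem from a simulated flask for substances that don't exist; scatter was added.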